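**Plan**
1. Numbering (daucane): C1 is the ring-fusion carbon with the angular methyl C15. C2/C3 are ring CH2, C4 the isopropyl carbinol, C5 the ring-fusion CH, C6 the ester carbon, C7 a CH2. C8 is the spiro carbon with the epoxide CH2 C14, and C9/C10 are the diol carbons (C10 on C1). β is the face of C15 and α the opposite face.
2. Retrosynthesis: cut the oxirane C–O bonds (back to C8=C14), the acyl–O6 bond, C10–O and the C4–isopropyl bond. Then cut C7–C8 and C1–C10 of the seven-membered ring, and last C5–C6 (vinyllithium plus Weinreb amide).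
3. Enabling feature: the cycloheptane ring C1/C5–C10 has oxygen on C6 and C9, the one-carbon branch C14 on C8 between them, and the quaternary C1 next to C10. This is the pattern of a cyclohepta-1,4-diene built from a 2-silyloxydiene (C7=C6–C5=C1) and a silyloxyvinyl carbenoid (C8 bearing ester carbon C14, C9=C10).
4. Forward: the cyclopentene ring comes with the starting bromoenone. The seven-membered ring closes in step 6 by cyclopropanation of C6=C7 and divinylcyclopropane rearrangement. C4–C6 are adjusted first, then C8–C10, and the oxirane is made last.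
5. Stereochemistry: C1 from the chiral dirhodium catalyst; C5 by equilibration to the trans-fused ketone; C4 by α-face Grignard addition anti to C15; C6 by hydride delivery from the 4β-hydroxyl group; C10 by α-face Rubottom oxidation; C9 by Felkin–Anh reduction; C8 by hydroxyl-directed epoxidation.

Key step: step 6

Assumption: Rh2(S-PTAD)4 is taken to select the face of C6=C7 that leads to the C1 configuration of the target; if the sense of induction is the opposite, the mirror-image catalyst Rh2(R-PTAD)4 is used and nothing else changes.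

**Step 1**
Reactants: 1 2-bromo-3-methylcyclopent-2-en-1-one
Product: 2 6-bromo-7-methyl-1,4-dioxaspiro[4.4]non-6-ene
Conditions: HOCH2CH2OH, p-TsOH·H2O (cat.), benzene, reflux, Dean–Stark trap
Reagents that add atoms: ethylene glycol, OCCO
Why: Acid-catalysed ketalisation with azeotropic removal of water is routine for 2-bromocycloalkenones, in which the halogen keeps the double bond in place, and it masks the C4 carbonyl group for the lithiation.

**Step 2**
Reactants: 2 6-bromo-7-methyl-1,4-dioxaspiro[4.4]non-6-ene; 3 N-methoxy-N-methylacetamide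
Product: 5 1-(7-methyl-1,4-dioxaspiro[4.4]non-6-en-6-yl)ethan-1-one, via vinyllithium 4 (not isolated)
Conditions: n-BuLi, THF, −78 °C; then 3, −78 → 0 °C; H2O quench
Reagents that add atoms: none
Why: Bromine–lithium exchange gives the vinyllithium, and its addition to the amide stops at the chelated adduct, so that the methyl ketone carrying C6 and C7 is released only on quenching (Weinreb ketone synthesis).

**Step 3**
Reactants: 5 1-(7-methyl-1,4-dioxaspiro[4.4]non-6-en-6-yl)ethan-1-one
Product: 6 7-methyl-6-[1-(triethylsilyloxy)ethenyl]-1,4-dioxaspiro[4.4]non-6-ene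
Conditions: LiN(i-Pr)2, THF, −78 °C; then Et3SiCl, −78 → 0 °C
Reagents that add atoms: chlorotriethylsilane, CC[Si](Cl)(CC)CC
Why: Kinetic deprotonation of the enone at the acetyl methyl group and O-silylation of the cross-conjugated enolate give the 2-silyloxydiene, and the labile triethylsilyl group is chosen so that this enol ether can later be cleaved beside the second one.

**Step 4**
Reactants: 7 methyl acetoacetate
Product: 8 methyl 2-diazo-3-oxobutanoate
Conditions: 4-acetamidobenzenesulfonyl azide, Et3N, MeCN, 0 °C → rt
Reagents that add atoms: 4-acetamidobenzenesulfonyl azide, CC(=O)Nc1ccc(cc1)S(=O)(=O)N=[N+]=[N-]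
Why: Regitz diazo transfer to the active methylene group of a β-keto ester is a standard and reliable reaction.

**Step 5**
Reactants: 8 methyl 2-diazo-3-oxobutanoate
Product: 9 methyl 2-diazo-3-(triisopropylsilyloxy)but-3-enoate
Conditions: i-Pr3SiOTf, Et3N, CH2Cl2, 0 °C
Reagents that add atoms: triisopropylsilyl triflate, CC(C)[Si](C(C)C)(C(C)C)OS(=O)(=O)C(F)(F)F
Why: Soft enolisation and O-silylation of the diazo keto ester give the silyloxyvinyl diazoacetate, and the bulky triisopropylsilyl group is chosen because this vinylogous silyl carbonate has to last until step 13.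

**Step 6**
Reactants: 6 7-methyl-6-[1-(triethylsilyloxy)ethenyl]-1,4-dioxaspiro[4.4]non-6-ene; 9 methyl 2-diazo-3-(triisopropylsilyloxy)but-3-enoate
Product: 11 (1R)-cycloheptadiene bis(silyl enol ether) [hydroazulene core; C5=C6–OSiEt3; C8(CO2Me)=C9–OSi(i-Pr)3; C4 ethylene ketal; C1 methyl], via cis-divinylcyclopropane 10 (not isolated)
Conditions: Rh2(S-PTAD)4 (1 mol %), slow addition of 9 to 6, hexanes, −25 °C → rt; then 60 °C
Reagents that add atoms: none
Why: Nitrogen loss from 9 at the divalent rhodium dimer gives a donor–acceptor vinylcarbenoid, which cyclopropanates the terminal C6=C7 enol ether bond of 6 and so forms C7–C8 together with a temporary C6–C8 bond; the closest known reaction type is the tandem cyclopropanation–Cope rearrangement (formal 4+3 cycloaddition) of vinyldiazoacetates with 1,3-dienes. The seven-membered ring is closed by sigmatropic ring expansion and not by direct cyclisation: cis-divinylcyclopropane 10 passes through an endo boat transition state in which strain release breaks C6–C8 while C10 bonds to C1. The breaking bond lies between the silyloxy donor on C6 and the ester acceptor on C8, which lowers the barrier and compensates for the C15 methyl group that has to point into the boat, so that gentle heating should finish the shift. C1, the only stereocentre left in 11, is controlled by the chiral carboxylate ligands, which select the face of C6=C7 (6R,8S in 10), and the boat geometry relays this choice because C10 can reach only one face of C5=C1. The step needs site selectivity, secured by the steric shielding of the tetrasubstituted C5=C1 bond and the higher nucleophilicity of the terminal enol ether, and carbenoid rather than vinylogous reactivity, favoured by the hydrocarbon solvent and the carboxylate catalyst. It also needs the two alkenyl groups cis on the cyclopropane, which is the normal outcome for donor–acceptor carbenoids, and a trans isomer could still funnel into 11 on heating through reversible opening of the donor–acceptor bond.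

**Step 7**
Reactants: 11 (1R)-cycloheptadiene bis(silyl enol ether)
Product: 12 trans-fused C6 ketone [5α-H; 1β-methyl; C8(CO2Me)=C9–OSi(i-Pr)3; C4 ethylene ketal]
Conditions: Et3N·3HF, THF, 0 °C; then DBU (0.2 equiv), toluene, rt
Reagents that add atoms: none
Why: Fluoride-mediated cleavage should remove the small electron-rich triethylsilyl enol ether much faster than the hindered triisopropylsilyl group while the nearly neutral medium spares the ketal, and base equilibration of the epimerisable C5 should then give the trans-fused ketone (H-5 α, anti to C15), the more stable epimer in angular-methyl hydroazulenones of this type.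

**Step 8**
Reactants: 12 trans-fused C6 ketone
Product: 13 6β-alcohol of 12 [5α-H; C4 ethylene ketal]
Conditions: LiBH(s-Bu)3, THF, −78 °C; H2O quench
Reagents that add atoms: none
Why: This bulky-hydride reduction touches only the ketone and should approach C6 from the α face, away from the syn-axial C15 methyl group, to give the 6β-alcohol, which serves merely as a masked ketone because the centre is reset in steps 11 and 12.

**Step 9**
Reactants: 13 6β-alcohol
Product: 14 6β-hydroxy C4 ketone [5α-H; C8(CO2Me)=C9–OSi(i-Pr)3]
Conditions: PPTS, acetone–H2O, 40 °C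
Reagents that add atoms: water, O
Why: Mild acid-catalysed ketal hydrolysis frees the cyclopentanone, while the push–pull triisopropylsilyl enol ether is not protonated at carbon by the pyridinium salt and the β-hydroxy ketone should not dehydrate at this acidity.

**Step 10**
Reactants: 14 6β-hydroxy C4 ketone
Product: 15 4β,6β-diol bearing the 4α-isopropyl group
Conditions: i-PrMgCl (3.5 equiv), LaCl3·2LiCl (1.1 equiv), THF, −30 → 0 °C
Reagents that add atoms: isopropylmagnesium chloride, CC(C)[Mg]Cl
Why: The lanthanum-salt-promoted Grignard 1,2-addition suppresses enolisation and reduction of the cyclopentanone, and after deprotonation of the 6-hydroxyl group the reagent should attack C4 from the open α face because the β face carries C15 and the 6β-alkoxide, which gives the 4β-alcohol.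

**Step 11**
Reactants: 15 4β,6β-diol
Product: 16 4β-hydroxy C6 ketone [4α-isopropyl; 5α-H]
Conditions: Dess–Martin periodinane, pyridine, CH2Cl2, 0 °C → rt
Reagents that add atoms: none
Why: Dess–Martin oxidation converts the only secondary alcohol into the ketone under conditions that spare the tertiary aldol and the enol ether, and C5 should hold its configuration because C6 trans to the 4α-isopropyl group on the cyclopentane is also the more stable arrangement.

**Step 12**
Reactants: 16 4β-hydroxy C6 ketone
Product: 17 4β,6α-diol [C8(CO2Me)=C9–OSi(i-Pr)3]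
Conditions: Me4NBH(OAc)3, MeCN–AcOH, −30 °C
Reagents that add atoms: none
Why: In the Evans–Saksena reduction the 4β-hydroxyl group binds boron and delivers hydride intramolecularly to the β face of the C6 carbonyl group, which should give the 1,3-anti diol with the 6α-hydroxyl group regardless of the shielding by C15.

**Step 13**
Reactants: 17 4β,6α-diol
Product: 19 4β,6α-dihydroxydauc-8(14)-en-9-one, via allylic alcohol 18 (not isolated)
Conditions: i-Bu2AlH (6 equiv), CH2Cl2, −78 → 0 °C; then 1 M HCl, THF, 0 °C
Reagents that add atoms: none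
Why: 1,2-Reduction of the β-silyloxy acrylate to the allylic alcohol, followed by acid-induced loss of the C14 hydroxyl group pushed out by the enol ether oxygen and desilylation (a Stork–Danheiser-type transposition), turns the ester carbon into the exocyclic methylene group and frees the C9 ketone.

**Step 14**
Reactants: 19 4β,6α-dihydroxydauc-8(14)-en-9-one
Product: 20 4β-hydroxy-9-oxodauc-8(14)-en-6α-yl 3-methylbutanoate
Conditions: isovaleric anhydride, Et3N, DMAP (cat.), CH2Cl2, 0 °C → rt
Reagents that add atoms: 3-methylbutanoic anhydride, CC(C)CC(=O)OC(=O)CC(C)C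
Why: DMAP-catalysed acylation should take place only at the equatorial secondary 6α-hydroxyl group because the tertiary 4-hydroxyl group next to the isopropyl group is too hindered.

**Step 15**
Reactants: 20 4β-hydroxy-9-oxodauc-8(14)-en-6α-yl 3-methylbutanoate
Product: 21 bis(triethylsilyl) compound [C14=C8–C9(OSiEt3)=C10 diene; 4β-OSiEt3; 6α-isovalerate]
Conditions: Et3SiOTf (3 equiv), Et3N, CH2Cl2, 0 °C
Reagents that add atoms: triethylsilyl triflate, CC[Si](CC)(CC)OS(=O)(=O)C(F)(F)F
Why: Soft enolisation of the enone can remove a proton only from C10 and so gives the cross-conjugated 2-silyloxydiene, the tertiary alcohol is silylated at the same time, and the ester is not enolised under these conditions.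

**Step 16**
Reactants: 21 bis(triethylsilyl) compound
Product: 22 10α-(triethylsilyloxy) enone [C8=C14; C9 ketone; 4β-OSiEt3; 6α-isovalerate]
Conditions: dimethyldioxirane, acetone–CH2Cl2, −78 → 0 °C
Reagents that add atoms: dimethyldioxirane, CC1(C)OO1
Why: In this Rubottom oxidation the electrophilic oxidant attacks the most electron-rich double bond, C9=C10, from the α face opposite to the C15 methyl group on the neighbouring C1, and silyl migration should give the 10α-silyloxy enone.

**Step 17**
Reactants: 22 10α-(triethylsilyloxy) enone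
Product: 23 9α-alcohol [C8=C14; 10α-OSiEt3; 4β-OSiEt3; 6α-isovalerate]
Conditions: NaBH4, CeCl3·7H2O, MeOH, −78 °C
Reagents that add atoms: none
Why: The Luche reduction secures 1,2-addition to the enone, and the axial 10α-silyloxy group, which stands perpendicular to the carbonyl plane, should steer the small hydride to the opposite β face (polar Felkin–Anh control) and so give the equatorial 9α-alcohol cis to O-10.

**Step 18**
Reactants: 23 9α-alcohol
Product: 24 4β,9α,10α-trihydroxydauc-8(14)-en-6α-yl 3-methylbutanoate
Conditions: HF·pyridine, pyridine, THF, 0 °C → rt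
Reagents that add atoms: none
Why: Buffered fluoride-mediated desilylation removes both triethylsilyl ethers under conditions too mild to affect the ester or the allylic alcohol.

**Step 19**
Reactants: 24 4β,9α,10α-trihydroxydauc-8(14)-en-6α-yl 3-methylbutanoate
Product: 25 (1S,4R,5S,6S,8S,9S,10S)-8,14-epoxy-4,9,10-trihydroxydaucan-6-yl 3-methylbutanoate (target)
Conditions: VO(acac)2 (cat.), t-BuOOH, CH2Cl2, 0 °C
Reagents that add atoms: tert-butyl hydroperoxide, CC(C)(C)OO
Why: In the vanadium-catalysed hydroxyl-directed epoxidation the peroxide is held by the allylic 9α- and the homoallylic 10α-hydroxyl groups, both on the α face, so that oxygen should be delivered to the α face of C8=C14 and set C8.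

**Compound list**
1 | 2-bromo-3-methylcyclopent-2-en-1-one | CC1=C(Br)C(=O)CC1 | starting material
2 | 6-bromo-7-methyl-1,4-dioxaspiro[4.4]non-6-ene | CC1=C(Br)C2(CC1)OCCO2 | intermediate
3 | N-methoxy-N-methylacetamide | CON(C)C(C)=O | starting material
4 | (7-methyl-1,4-dioxaspiro[4.4]non-6-en-6-yl)lithium (not isolated) | [Li]C1=C(C)CCC12OCCO2 | intermediate
5 | 1-(7-methyl-1,4-dioxaspiro[4.4]non-6-en-6-yl)ethan-1-one | CC(=O)C1=C(C)CCC12OCCO2 | intermediate
6 | 7-methyl-6-[1-(triethylsilyloxy)ethenyl]-1,4-dioxaspiro[4.4]non-6-ene | C=C(O[Si](CC)(CC)CC)C1=C(C)CCC12OCCO2 | intermediate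
7 | methyl acetoacetate | COC(=O)CC(C)=O | starting material
8 | methyl 2-diazo-3-oxobutanoate | COC(=O)C(=[N+]=[N-])C(C)=O | intermediate
9 | methyl 2-diazo-3-(triisopropylsilyloxy)but-3-enoate | COC(=O)C(=[N+]=[N-])C(=C)O[Si](C(C)C)(C(C)C)C(C)C | intermediate
10 | methyl (1S,2R)-2-(7-methyl-1,4-dioxaspiro[4.4]non-6-en-6-yl)-2-(triethylsilyloxy)-1-[1-(triisopropylsilyloxy)ethenyl]cyclopropane-1-carboxylate (cis-divinylcyclopropane, not isolated) | C=C(O[Si](C(C)C)(C(C)C)C(C)C)[C@@]1(C(=O)OC)C[C@@]1(O[Si](CC)(CC)CC)C1=C(C)CCC12OCCO2 | intermediate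
11 | (1R)-cycloheptadiene bis(silyl enol ether): C5=C6–OSiEt3, C8(CO2Me)=C9–OSi(i-Pr)3, C4 ethylene ketal, C1 methyl | CC[Si](CC)(CC)OC1=C2C3(OCCO3)CC[C@]2(C)CC(O[Si](C(C)C)(C(C)C)C(C)C)=C(C(=O)OC)C1 | intermediate
12 | trans-fused C6 ketone: 5α-H, 1β-methyl, C4 ethylene ketal | O=C1CC(C(=O)OC)=C(O[Si](C(C)C)(C(C)C)C(C)C)C[C@@]2(C)CCC3(OCCO3)[C@H]12 | intermediate
13 | 6β-alcohol, C4 ethylene ketal | O[C@@H]1CC(C(=O)OC)=C(O[Si](C(C)C)(C(C)C)C(C)C)C[C@@]2(C)CCC3(OCCO3)[C@H]12 | intermediate
14 | 6β-hydroxy C4 ketone | O[C@@H]1CC(C(=O)OC)=C(O[Si](C(C)C)(C(C)C)C(C)C)C[C@@]2(C)CCC(=O)[C@H]12 | intermediate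
15 | 4β,6β-diol with 4α-isopropyl | O[C@@H]1CC(C(=O)OC)=C(O[Si](C(C)C)(C(C)C)C(C)C)C[C@@]2(C)CC[C@@](O)(C(C)C)[C@H]12 | intermediate
16 | 4β-hydroxy C6 ketone | O=C1CC(C(=O)OC)=C(O[Si](C(C)C)(C(C)C)C(C)C)C[C@@]2(C)CC[C@@](O)(C(C)C)[C@H]12 | intermediate
17 | 4β,6α-diol | O[C@H]1CC(C(=O)OC)=C(O[Si](C(C)C)(C(C)C)C(C)C)C[C@@]2(C)CC[C@@](O)(C(C)C)[C@H]12 | intermediate
18 | 4β,6α,14-triol with C8=C9–OSi(i-Pr)3 (allylic alcohol, not isolated) | O[C@H]1CC(CO)=C(O[Si](C(C)C)(C(C)C)C(C)C)C[C@@]2(C)CC[C@@](O)(C(C)C)[C@H]12 | intermediate
19 | 4β,6α-dihydroxydauc-8(14)-en-9-one | O[C@H]1CC(=C)C(=O)C[C@@]2(C)CC[C@@](O)(C(C)C)[C@H]12 | intermediate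
20 | 4β-hydroxy-9-oxodauc-8(14)-en-6α-yl 3-methylbutanoate | CC(C)CC(=O)O[C@H]1CC(=C)C(=O)C[C@@]2(C)CC[C@@](O)(C(C)C)[C@H]12 | intermediate
21 | 4β,9-bis(triethylsilyloxy)dauca-8(14),9-dien-6α-yl 3-methylbutanoate | CC(C)CC(=O)O[C@H]1CC(=C)C(O[Si](CC)(CC)CC)=C[C@@]2(C)CC[C@@](O[Si](CC)(CC)CC)(C(C)C)[C@H]12 | intermediate
22 | 4β,10α-bis(triethylsilyloxy)-9-oxodauc-8(14)-en-6α-yl 3-methylbutanoate | CC(C)CC(=O)O[C@H]1CC(=C)C(=O)[C@@H](O[Si](CC)(CC)CC)[C@@]2(C)CC[C@@](O[Si](CC)(CC)CC)(C(C)C)[C@H]12 | intermediate
23 | 9α-hydroxy-4β,10α-bis(triethylsilyloxy)dauc-8(14)-en-6α-yl 3-methylbutanoate | CC(C)CC(=O)O[C@H]1CC(=C)[C@@H](O)[C@@H](O[Si](CC)(CC)CC)[C@@]2(C)CC[C@@](O[Si](CC)(CC)CC)(C(C)C)[C@H]12 | intermediate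
24 | 4β,9α,10α-trihydroxydauc-8(14)-en-6α-yl 3-methylbutanoate | CC(C)CC(=O)O[C@H]1CC(=C)[C@@H](O)[C@@H](O)[C@@]2(C)CC[C@@](O)(C(C)C)[C@H]12 | intermediate
25 | (1S,4R,5S,6S,8S,9S,10S)-8,14-epoxy-4,9,10-trihydroxydaucan-6-yl 3-methylbutanoate | CC(C)CC(=O)O[C@H]1C[C@]2(CO2)[C@@H](O)[C@@H](O)[C@@]2(C)CC[C@@](O)(C(C)C)[C@H]12 | target

**Step count**
Total steps: 19. Longest linear sequence: 17 steps (from 1 through steps 1–3 and 6–19).

**Steps most likely to fail**

Step 6 (cyclopropanation–Cope rearrangement).
- The nucleophilic enol ether could attack the vinylogous end C10 of the carbenoid instead of C8.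
- The donor–acceptor cyclopropane could open heterolytically before the sigmatropic shift, with loss of material and of enantiomeric purity.
- The shift could stall for steric reasons.

The fallback keeps the ring construction but brings in the C6 oxygen afterwards. It sets out from 2 and comes back at 12. Suzuki–Miyaura coupling of 2 with potassium vinyltrifluoroborate (PdCl2(dppf), Cs2CO3, THF–H2O) would give 6-ethenyl-7-methyl-1,4-dioxaspiro[4.4]non-6-ene F1. Its monosubstituted vinyl group is the best documented kind of partner for 9 under Rh2(S-PTAD)4. The C6-unsubstituted cis-divinylcyclopropane F2 would form and rearrange to the C6-unsubstituted cycloheptadiene F3. Hydroboration–oxidation (BH3·SMe2, then NaBO3) of the trisubstituted C5=C6 bond would place the hydroxyl group on C6 and give the 6-hydroxy ketal F4, drawn for syn addition to the α face. Dess–Martin oxidation followed by the DBU equilibration of step 7 would lead to 12 whichever face the borane had chosen.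

Step 10 (isopropyl addition). Enolisation of the hindered cyclopentanone, hydride transfer from the isopropyl reagent (reduction in place of addition) or retro-aldol cleavage of the metal aldolate could consume 14. The fallback sets out from 14 and returns at 15. The smaller sp2 nucleophile isopropenylmagnesium bromide cannot act as a hydride donor. It would be added under the same LaCl3·2LiCl promotion to give the 4α-isopropenyl 4β,6β-diol F5. Hydrogenation over RhCl(PPh3)3 would then saturate only the 1,1-disubstituted double bond, the tetrasubstituted push–pull alkene being inert.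

Step 17 (reduction at C9). Poor or inverted facial selectivity is possible because the C15 methyl group is syn-axial to the β-face trajectory at C9, so the hydride might arrive from the α face. The fallback accepts this bias and corrects it by substitution. It sets out from 22 and returns at 23. The same reduction would then give the 9β-alcohol F6. Mitsunobu reaction with chloroacetic acid (PPh3, DIAD, toluene) would invert C9 to the 9α-chloroacetate F7. Thiourea (NaHCO3, EtOH) would remove the chloroacetyl group selectively in the presence of the isovalerate.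

**Further compounds**
F1 | step 6 | 6-ethenyl-7-methyl-1,4-dioxaspiro[4.4]non-6-ene | C=CC1=C(C)CCC12OCCO2
F2 | step 6 | C6-unsubstituted cis-divinylcyclopropane | C=C(O[Si](C(C)C)(C(C)C)C(C)C)[C@@]1(C(=O)OC)C[C@H]1C1=C(C)CCC12OCCO2
F3 | step 6 | C6-unsubstituted cycloheptadiene (C5=C6–H, C8(CO2Me)=C9–OSi(i-Pr)3, C4 ethylene ketal) | COC(=O)C1=C(O[Si](C(C)C)(C(C)C)C(C)C)C[C@@]2(C)CCC3(OCCO3)C2=CC1
F4 | step 6 | 6-hydroxy ketal (5α-H, 6α-OH) | O[C@H]1CC(C(=O)OC)=C(O[Si](C(C)C)(C(C)C)C(C)C)C[C@@]2(C)CCC3(OCCO3)[C@H]12
F5 | step 10 | 4α-isopropenyl 4β,6β-diol | O[C@@H]1CC(C(=O)OC)=C(O[Si](C(C)C)(C(C)C)C(C)C)C[C@@]2(C)CC[C@@](O)(C(C)=C)[C@H]12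
F6 | step 17 | 9β-alcohol (C9 epimer of 23) | CC(C)CC(=O)O[C@H]1CC(=C)[C@H](O)[C@@H](O[Si](CC)(CC)CC)[C@@]2(C)CC[C@@](O[Si](CC)(CC)CC)(C(C)C)[C@H]12
F7 | step 17 | 9α-chloroacetate | CC(C)CC(=O)O[C@H]1CC(=C)[C@@H](OC(=O)CCl)[C@@H](O[Si](CC)(CC)CC)[C@@]2(C)CC[C@@](O[Si](CC)(CC)CC)(C(C)C)[C@H]12
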